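**Retrosynthetic overview**
1. The quinone comes from the 2,6-disubstituted phenol 19 by para-oxygenation in the last step. No ring is built: the benzene ring of o-cresol is carried through and only oxidised at the end.
2. The C11′ CH2OH group and the E-trisubstituted alkene come from the (R)-propargylic alcohol 16 (hydroxyl-directed trans-hydrostannation, Sn→Li, CH2O).
3. The C12′–O stereocentre comes from the racemic propargylic carbonate 14 by an enantioconvergent Ni-catalysed C–O bond formation (key step).
4. Carbonate 14 comes from allylic bromide 7, the propyne dianion and 4-methylpent-3-enal in one flask.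
5. Bromide 7 comes from o-cresol and geranyl bromide (ortho C-allylation), then terminal allylic oxidation and bromination.

Assumption: the side chain is numbered C1′ (ring CH2) to C16′; the stereocentre C12′ is R by CIP as read from the SMILES, and the CH2OH sits on C11′.

**Step 1**
Reactants: 1 2-methylphenol (o-cresol); 2 geranyl bromide [(2E)-1-bromo-3,7-dimethylocta-2,6-diene]
Product: 4 2-[(2E)-3,7-dimethylocta-2,6-dien-1-yl]-6-methylphenol, via sodium 2-methylphenolate 3 (not isolated)
Conditions: NaH, toluene, 0 °C→rt; then 2, rt, 24 h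
Reagents that add atoms: none
Why: Sodium aryloxide aggregates in a non-polar solvent alkylate at the only free ortho carbon (phenoxide ortho C-allylation, SN2 at the primary allylic bromide with the 2E geometry kept) and the dienone tautomerises to the phenol, the O- and para-alkylated by-products being removed by chromatography.

**Step 2**
Reactants: 4 2-[(2E)-3,7-dimethylocta-2,6-dien-1-yl]-6-methylphenol
Product: 5 tert-butyl{2-[(2E)-3,7-dimethylocta-2,6-dien-1-yl]-6-methylphenoxy}dimethylsilane
Conditions: TBSCl, imidazole, DMF, rt→40 °C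
Reagents that add atoms: tert-butyldimethylsilyl chloride, CC(C)(C)[Si](C)(C)Cl
Why: Standard silylation masks the acidic phenol for the organolithium and Ni(0) steps.

**Step 3**
Reactants: 5 tert-butyl{2-[(2E)-3,7-dimethylocta-2,6-dien-1-yl]-6-methylphenoxy}dimethylsilane
Product: 6 (2E,6E)-8-[2-(tert-butyldimethylsilyloxy)-3-methylphenyl]-2,6-dimethylocta-2,6-dien-1-ol
Conditions: SeO2 (0.3 equiv), salicylic acid (cat.), t-BuOOH, CH2Cl2, 0 °C→rt, stopped at partial conversion
Reagents that add atoms: selenium dioxide, O=[Se]=O (oxygen carrier), turned over by tert-butyl hydroperoxide, CC(C)(C)OO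
Why: Catalytic SeO2 allylic oxidation (ene reaction, then [2,3]-sigmatropic shift) attacks the E-methyl group of the terminal, least hindered trisubstituted alkene and gives the (E)-allylic alcohol.

**Step 4**
Reactants: 6 (2E,6E)-8-[2-(tert-butyldimethylsilyloxy)-3-methylphenyl]-2,6-dimethylocta-2,6-dien-1-ol
Product: 7 tert-butyl{2-[(2E,6E)-8-bromo-3,7-dimethylocta-2,6-dien-1-yl]-6-methylphenoxy}dimethylsilane
Conditions: CBr4, PPh3, CH2Cl2, −20→0 °C
Reagents that add atoms: carbon tetrabromide, BrC(Br)(Br)Br
Why: Appel bromination substitutes the primary allylic alcohol by SN2 without allylic shift or loss of alkene geometry.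

**Step 5**
Reactants: 8 4-methylpent-3-en-1-ol
Product: 9 4-methylpent-3-enal
Conditions: Dess–Martin periodinane, NaHCO3, CH2Cl2, 0 °C; used at once as a cold solution
Reagents that add atoms: none
Why: Buffered Dess–Martin oxidation gives the β,γ-unsaturated aldehyde under conditions too mild to move the double bond into conjugation.

**Step 6**
Reactants: 7 tert-butyl{2-[(2E,6E)-8-bromo-3,7-dimethylocta-2,6-dien-1-yl]-6-methylphenoxy}dimethylsilane; 10 propyne; 9 4-methylpent-3-enal
Product: 14 racemic tert-butyl{2-[(2E,6E)-12-(methoxycarbonyloxy)-3,7,15-trimethylhexadeca-2,6,14-trien-10-yn-1-yl]-6-methylphenoxy}dimethylsilane, via 1,3-dilithiopropyne 11 (not isolated), via lithium acetylide 12 (not isolated), via lithium alkoxide 13 (not isolated)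
Conditions: 10, n-BuLi (2 equiv), TMEDA, THF–hexane, −78→0 °C; 7, −78→−20 °C; 9, −78 °C; ClCO2Me, −78→0 °C
Reagents that add atoms: methyl chloroformate, COC(=O)Cl
Why: 1,3-Dilithiopropyne is alkylated at its sp3 carbon by the primary allylic bromide (SN2, 6E geometry kept), the resulting acetylide adds 1,2 to the aldehyde (acetylide addition) and the alkoxide is trapped as the carbonate; the C12′ centre is deliberately formed racemic.

**Step 7**
Reactants: 14 racemic propargylic methyl carbonate (as named in step 6)
Product: 15 tert-butyl{2-[(2E,6E,12R)-12-acetoxy-3,7,15-trimethylhexadeca-2,6,14-trien-10-yn-1-yl]-6-methylphenoxy}dimethylsilane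
Conditions: Ni(cod)2 (5 mol%), (R)-DTBM-SEGPHOS (6 mol%), AcOH, i-Pr2NEt, THF, 0 °C
Reagents that add atoms: acetic acid, CC(=O)O
Why: Proposed new method: Ni-catalysed enantioconvergent decarboxylative propargylic acetoxylation, in which Ni(0) ionises both enantiomers of the carbonate by anti-SN2′ oxidative addition to η3-propargyl/allenyl Ni(II) species that interconvert (η3–η1–η3) faster than they are trapped, the methoxide released is quenched by the ammonium acetate, and acetate attacks the propargylic carbon C12′ from outside the metal under control of the chiral bisphosphine to form the C12′–O bond as the R centre (the chelating ligand leaves no cis site for β-hydride loss to the enyne, and the ligand antipode is matched to R in a model run); the closest known reaction type is the Ni-catalysed asymmetric propargylic substitution of racemic internal propargylic carbonates with amine and soft carbon nucleophiles, which has not been shown for carboxylate oxygen nucleophiles on alkyl-substituted substrates.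

**Step 8**
Reactants: 15 (12R)-propargylic acetate silyl ether (as named in step 7)
Product: 16 2-[(2E,6E,12R)-12-hydroxy-3,7,15-trimethylhexadeca-2,6,14-trien-10-yn-1-yl]-6-methylphenol
Conditions: K2CO3 (cat.), MeOH, rt→40 °C
Reagents that add atoms: none
Why: Methoxide-catalysed transesterification cleaves the acetate at the acyl–O bond (C12′–O bond and configuration untouched) and methanolysis removes the aryl silyl ether in the same operation.

**Step 9**
Reactants: 16 2-[(2E,6E,12R)-12-hydroxy-3,7,15-trimethylhexadeca-2,6,14-trien-10-yn-1-yl]-6-methylphenol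
Product: 17 2-[(2E,6E,10Z,12R)-12-hydroxy-3,7,15-trimethyl-11-(tributylstannyl)hexadeca-2,6,10,14-tetraen-1-yl]-6-methylphenol
Conditions: [Cp*RuCl]4 (2 mol%), Bu3SnH, CH2Cl2, rt
Reagents that add atoms: tributyltin hydride, CCCC[SnH](CCCC)CCCC
Why: Hydroxyl-directed Ru-catalysed trans-hydrostannation of a propargylic alcohol puts tin on the alkyne carbon next to the carbinol (OH···Cl–Ru hydrogen bond) and adds H and Sn anti, which fixes C9′ trans to C12′.

**Step 10**
Reactants: 17 (10Z,12R)-alkenylstannane (as named in step 9)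
Product: 19 2-[(2E,6E,10E,12R)-12-hydroxy-11-(hydroxymethyl)-3,7,15-trimethylhexadeca-2,6,10,14-tetraen-1-yl]-6-methylphenol, via trilithio alkenyllithium 18 (not isolated)
Conditions: MeLi (4 equiv), THF, −78→−10 °C; (CH2O)n, −78 °C→rt; H2O
Reagents that add atoms: formaldehyde (from paraformaldehyde), C=O
Why: Tin–lithium exchange gives the configurationally stable alkenyllithium (held by the neighbouring lithium alkoxide) with retention, and its addition to formaldehyde turns C–Sn into C–CH2OH with the alkene geometry of the target.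

**Step 11**
Reactants: 19 2-[(2E,6E,10E,12R)-12-hydroxy-11-(hydroxymethyl)-3,7,15-trimethylhexadeca-2,6,10,14-tetraen-1-yl]-6-methylphenol
Product: 20 2-[(2E,6E,10E,12R)-12-hydroxy-11-(hydroxymethyl)-3,7,15-trimethylhexadeca-2,6,10,14-tetraen-1-yl]-6-methylcyclohexa-2,5-diene-1,4-dione (CNP0201434.1)
Conditions: Fremy's salt (2.5 equiv), KH2PO4, acetone–H2O, rt
Reagents that add atoms: potassium nitrosodisulfonate (Fremy's salt), [K+].[K+].[O]N(S(=O)(=O)[O-])S(=O)(=O)[O-]
Why: Teuber oxidation converts a 2,6-dialkylphenol with a free para position into the para-benzoquinone through the phenoxyl radical (new C4–O bond), and leaves the allylic diol and the trisubstituted alkenes untouched.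

**Compound list**
1 | 2-methylphenol | Cc1ccccc1O | starting material
2 | geranyl bromide | CC(C)=CCC/C(C)=C/CBr | starting material
3 | sodium 2-methylphenolate | Cc1ccccc1[O-].[Na+] | intermediate
4 | 2-[(2E)-3,7-dimethylocta-2,6-dien-1-yl]-6-methylphenol | CC(C)=CCC/C(C)=C/Cc1cccc(C)c1O | intermediate
5 | tert-butyl{2-[(2E)-3,7-dimethylocta-2,6-dien-1-yl]-6-methylphenoxy}dimethylsilane | CC(C)=CCC/C(C)=C/Cc1cccc(C)c1O[Si](C)(C)C(C)(C)C | intermediate
6 | (2E,6E)-8-[2-(tert-butyldimethylsilyloxy)-3-methylphenyl]-2,6-dimethylocta-2,6-dien-1-ol | OC/C(C)=C/CC/C(C)=C/Cc1cccc(C)c1O[Si](C)(C)C(C)(C)C | intermediate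
7 | tert-butyl{2-[(2E,6E)-8-bromo-3,7-dimethylocta-2,6-dien-1-yl]-6-methylphenoxy}dimethylsilane | BrC/C(C)=C/CC/C(C)=C/Cc1cccc(C)c1O[Si](C)(C)C(C)(C)C | intermediate
8 | 4-methylpent-3-en-1-ol | CC(C)=CCCO | starting material
9 | 4-methylpent-3-enal | CC(C)=CCC=O | intermediate
10 | propyne | CC#C | starting material
11 | 1,3-dilithiopropyne | [Li]CC#C[Li] | intermediate
12 | lithium (5E,9E)-11-[2-(tert-butyldimethylsilyloxy)-3-methylphenyl]-5,9-dimethylundeca-5,9-dien-1-yn-1-ide | [Li]C#CCC/C(C)=C/CC/C(C)=C/Cc1cccc(C)c1O[Si](C)(C)C(C)(C)C | intermediate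
13 | lithium alkoxide of the racemic C12′ propargylic alcohol (aryl TBS ether) | CC(C)=CCC(O[Li])C#CCC/C(C)=C/CC/C(C)=C/Cc1cccc(C)c1O[Si](C)(C)C(C)(C)C | intermediate
14 | racemic tert-butyl{2-[(2E,6E)-12-(methoxycarbonyloxy)-3,7,15-trimethylhexadeca-2,6,14-trien-10-yn-1-yl]-6-methylphenoxy}dimethylsilane | CC(C)=CCC(OC(=O)OC)C#CCC/C(C)=C/CC/C(C)=C/Cc1cccc(C)c1O[Si](C)(C)C(C)(C)C | intermediate
15 | tert-butyl{2-[(2E,6E,12R)-12-acetoxy-3,7,15-trimethylhexadeca-2,6,14-trien-10-yn-1-yl]-6-methylphenoxy}dimethylsilane | CC(C)=CC[C@@H](OC(C)=O)C#CCC/C(C)=C/CC/C(C)=C/Cc1cccc(C)c1O[Si](C)(C)C(C)(C)C | intermediate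
16 | 2-[(2E,6E,12R)-12-hydroxy-3,7,15-trimethylhexadeca-2,6,14-trien-10-yn-1-yl]-6-methylphenol | CC(C)=CC[C@@H](O)C#CCC/C(C)=C/CC/C(C)=C/Cc1cccc(C)c1O | intermediate
17 | 2-[(2E,6E,10Z,12R)-12-hydroxy-3,7,15-trimethyl-11-(tributylstannyl)hexadeca-2,6,10,14-tetraen-1-yl]-6-methylphenol | CC(C)=CC[C@@H](O)/C(=C/CC/C(C)=C/CC/C(C)=C/Cc1cccc(C)c1O)[Sn](CCCC)(CCCC)CCCC | intermediate
18 | trilithio species from 17: C11′ alkenyllithium, C12′ lithium alkoxide, lithium phenoxide | CC(C)=CC[C@@H](O[Li])/C([Li])=C/CC/C(C)=C/CC/C(C)=C/Cc1cccc(C)c1O[Li] | intermediate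
19 | 2-[(2E,6E,10E,12R)-12-hydroxy-11-(hydroxymethyl)-3,7,15-trimethylhexadeca-2,6,10,14-tetraen-1-yl]-6-methylphenol | CC(C)=CC[C@@H](O)/C(=C/CC/C(C)=C/CC/C(C)=C/Cc1cccc(C)c1O)CO | intermediate
20 | 2-[(2E,6E,10E,12R)-12-hydroxy-11-(hydroxymethyl)-3,7,15-trimethylhexadeca-2,6,10,14-tetraen-1-yl]-6-methylcyclohexa-2,5-diene-1,4-dione | CC(C)=CC[C@@H](O)/C(=C/CC/C(C)=C/CC/C(C)=C/CC1=CC(=O)C=C(C)C1=O)CO | target

**Step count and risks**
Total step count: 11. Longest linear sequence: 10 (steps 1–4 and 6–11); step 5 is a one-step side branch.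

The three steps most likely to fail:

Step 7 (the proposed new step). The Ni–propargyl species may lose a β-hydrogen from the doubly activated C13′ to give an enyne, acetate may attack the allenyl terminus, or the product acetate may re-ionise and lose ee. The fallback uses known chemistry and changes the way the stereocentre is set from C–O substitution to ketone reduction. It sets out from alkoxide 13, which is quenched with water instead of methyl chloroformate to give the racemic propargylic alcohol silyl ether F4. Dess–Martin oxidation gives the ynone F5. Noyori transfer hydrogenation with the preformed (R,R)-TsDPEN–Ru(p-cymene) catalyst in i-PrOH, without added base to spare the β,γ-unsaturated ketone, gives the (12R)-propargylic alcohol silyl ether F6; the sense is assigned by analogy with alkynyl methyl ketones. K2CO3/MeOH removes the aryl silyl group and the fallback comes back at 16.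

Step 10. Tin–lithium exchange on a hindered alkenylstannane that already carries two lithium oxides may be slow or end in protodestannylation. The fallback replaces the organolithium by a cross-coupling. It sets out from 17, which is treated with I2 in CH2Cl2 at −78 °C to give, with retention, the alkenyl iodide 2-[(2E,6E,10Z,12R)-12-hydroxy-11-iodo-3,7,15-trimethylhexadeca-2,6,10,14-tetraen-1-yl]-6-methylphenol F7. Stille coupling of F7 with (tributylstannyl)methanol (Pd(PPh3)4, dioxane, 90 °C) comes back at 19.

Step 6. The acetylide 12 of the valuable fragment may enolise the β,γ-unsaturated aldehyde 9 instead of adding to it. The fallback reverses the order of the two C–C bond formations, so that the aldehyde meets a cheap nucleophile used in excess. It sets out from 9: propynyllithium F1 (from 10 and n-BuLi) adds to 9 to give racemic 7-methyloct-6-en-2-yn-4-ol F2. Double deprotonation with n-BuLi/TMEDA at oxygen and at the propargylic methyl group gives the O,C-dilithio dianion F3. F3 is alkylated at carbon by bromide 7 and so comes back at alkoxide 13, which is trapped with methyl chloroformate to 14 as in the main route.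

Further compounds
F1 | step 6 | propynyllithium | [Li]C#CC
F2 | step 6 | racemic 7-methyloct-6-en-2-yn-4-ol | CC#CC(O)CC=C(C)C
F3 | step 6 | O,C-dilithio dianion of 7-methyloct-6-en-2-yn-4-ol | [Li]CC#CC(O[Li])CC=C(C)C
F4 | step 7 | racemic tert-butyl{2-[(2E,6E)-12-hydroxy-3,7,15-trimethylhexadeca-2,6,14-trien-10-yn-1-yl]-6-methylphenoxy}dimethylsilane | CC(C)=CCC(O)C#CCC/C(C)=C/CC/C(C)=C/Cc1cccc(C)c1O[Si](C)(C)C(C)(C)C
F5 | step 7 | tert-butyl{2-[(2E,6E)-3,7,15-trimethyl-12-oxohexadeca-2,6,14-trien-10-yn-1-yl]-6-methylphenoxy}dimethylsilane | CC(C)=CCC(=O)C#CCC/C(C)=C/CC/C(C)=C/Cc1cccc(C)c1O[Si](C)(C)C(C)(C)C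
F6 | step 7 | tert-butyl{2-[(2E,6E,12R)-12-hydroxy-3,7,15-trimethylhexadeca-2,6,14-trien-10-yn-1-yl]-6-methylphenoxy}dimethylsilane | CC(C)=CC[C@@H](O)C#CCC/C(C)=C/CC/C(C)=C/Cc1cccc(C)c1O[Si](C)(C)C(C)(C)C
F7 | step 10 | 2-[(2E,6E,10Z,12R)-12-hydroxy-11-iodo-3,7,15-trimethylhexadeca-2,6,10,14-tetraen-1-yl]-6-methylphenol | CC(C)=CC[C@@H](O)/C(I)=C/CC/C(C)=C/CC/C(C)=C/Cc1cccc(C)c1O
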